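At the reading, 20 min after the start, each of the five flasks below gives one number: the selectivity, meaning complex with one exchanged as a share of itself plus complex with two exchanged.

| setting | dusk | winter | spring | dawn | red | grey | violet | green | ochre |
|---|---|---|---|---|---|---|---|---|---|
| starting complex | 30 mM | 30 mM | 30 mM | 15 mM | 30 mM | 30 mM (fed, over 12 min) | 30 mM | 30 mM (in portions, 4, over 12 min) | 30 mM |
| incoming ligand | 18 mM | 25 mM | 40 mM | 18 mM | 18.0 mM | 18.0 mM | 18.0 mM (fed, over 80 s) | 18.0 mM | 18.0 mM (fed, over 12 min) |
| remark | run made earlier | run made earlier | run made earlier | run made earlier | everything together at the start | all else is in the flask from the start; the feed brings no volume worth counting | all else is in the flask from the start; the feed brings no volume worth counting | first portion at the start, last at 12 min | all else is in the flask from the start; the feed brings no volume worth counting |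
| time |  |  |  |  | 20 min | 20 min | 20 min | 20 min | 20 min |

| run | time / min | complex with one exchanged / % | complex with two exchanged / % |
|---|---|---|---|
| dusk | 1.50 | 7.6 | 0.7 |
| dusk | 4.00 | 5.1 | 0.8 |
| dusk | 8.00 | 3.1 | 0 |
| dusk | 20.0 | 1.3 | 0.5 |
| winter | 1.00 | 8.9 | 0 |
| winter | 2.00 | 7.9 | 1.3 |
| winter | 5.00 | 3.2 | 1.0 |
| winter | 12.0 | 2.7 | 0.6 |
| spring | 1.50 | 6.2 | 1.2 |
| spring | 4.00 | 3.2 | 1.5 |
| spring | 8.00 | 2.8 | 1.6 |
| spring | 12.0 | 1.5 | 1.0 |
| dawn | 3.00 | 6.3 | 1.2 |
| dawn | 6.00 | 4.2 | 0.5 |
| dawn | 10.0 | 3.2 | 1.0 |
| dawn | 12.0 | 3.9 | 1.1 |

(readings scatter by 0.5 percentage points)



* which flask leads in share of complex with one exchanged in complex with one exchanged plus complex with two exchanged ("all alike" within 1.5 percentage points) (red / grey / violet / green / ochre / all alike)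
* share of complex with one exchanged in complex with one exchanged plus complex with two exchanged at the end, red
* share of complex with one exchanged in complex with one exchanged plus complex with two exchanged at the end, grey
* share of complex with one exchanged in complex with one exchanged plus complex with two exchanged at the end, violet
* share of complex with one exchanged in complex with one exchanged plus complex with two exchanged at the end, green
* share of complex with one exchanged in complex with one exchanged plus complex with two exchanged at the end, ochre

Draw the curve of complex with one exchanged from the dusk run, whose charges are those of red. The dusk readings catch no climb: the first already stands at 7.6% at 1.50 min, and those after it lie lower. Between 1.50 min and 8.00 min the dusk readings fade at 0.138 min⁻¹, a half-life of 5.02 min. Between 8.00 min and 20.0 min the fade read from them slows to 0.0724 min⁻¹, so the dusk curve bends towards a level that these readings do not place.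

The last dusk reading over the first is 17.1%. Call this the kept fraction: the part of its early level that complex with one exchanged still shows at the reading. It is a reading, and the scatter of 0.5 percentage points is 38.5% of the late value.

Complex with two exchanged stays low, and its last dusk reading is 0.5%. My own estimate for red is therefore 72.2%, with violet beside it, since its feed of 80 s is shorter than the fade half-life. Ochre's incoming ligand goes in until 12 min, which leaves 1.59 dusk half-lives of fade before the reading. Grey and green have their incoming ligand in from the start, and the spring run, charged with more of it, reads 1.5% of complex with two exchanged at 4.00 min against 0.8% in dusk, so I put ochre first.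

The forecast gives red 72%, grey 68%, violet 73%, green 70% and ochre 90%, and it names ochre as leader, on the grounds that “Ochre keeps ligand scarce”.

The flask gives red 79.1%, grey 77.7%, violet 79.6%, green 72.5% and ochre 87.2%, so ochre leads.

    starting complex + incoming ligand ⇌ leaving ligand + complex with one exchanged (K = 64.0, k = 0.340 M⁻¹ s⁻¹)
    complex with one exchanged + incoming ligand ⇌ leaving ligand + complex with two exchanged (K = 4.20, k = 0.0980 M⁻¹ s⁻¹)
    complex with one exchanged ⇌ isomer of the product (K = 5.20, k = 0.00430 s⁻¹)
    complex with one exchanged + incoming ligand → over-reaction product (k = 2.60 M⁻¹ s⁻¹)
    incoming ligand → decomposed reagent (k = 0.00320 s⁻¹)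

Between ochre and green the gap of 15 points shrinks to 4.4 points when the passing of complex with one exchanged into isomer of the product is taken away, the largest single effect. In green, complex with one exchanged and isomer of the product relax by this step alone with a half-life of 2.25 min, short against 20 min. Take the kept fraction as the part of that pair standing as complex with one exchanged: ochre's 17.5% in the pair gives an estimate of 3.00% of complex with one exchanged, and with ochre's complex with two exchanged a share of 86.4%. The neighbour of green charged with 45 mM of incoming ligand holds 7.04% in the pair, which gives an estimate of 1.20% and a share of 58.2%, where that flask stands at 60.5%.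

(Readings and results come from a simulation with constants of no real substance; noise was put on by code.)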